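In a one-step world the starting complex lost in the west run would stand as complex with two exchanged. It doesn't: 14.0% of the charge is gone at 40.0 h, while the product reads 1%. So the product takes two steps, through complex with one exchanged.

| flask | starting complex | incoming ligand | scavenger | remark | time |
|---|---|---|---|---|---|
| north-west | 0.021 M | 0.132 M | 0.165 M | run made earlier |  |
| west | 0.84 M | 0.132 M | 0.165 M | run made earlier |  |
| zeta | 0.040 M | 0.132 M | 0.165 M |  | 50 h |
| theta | 0.12 M | 0.132 M | 0.165 M |  | 50 h |
| eta | 0.30 M | 0.132 M | 0.165 M |  | 50 h |
| epsilon | 1.0 M | 0.132 M | 0.165 M |  | 50 h |

| run | time / h | complex with two exchanged / % | starting complex / % |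
|---|---|---|---|
| north-west | 3.00 | 0 | 89 |
| north-west | 6.00 | 4 | 79 |
| north-west | 15.0 | 17 | 56 |
| north-west | 40.0 | 50 | 20 |
| west | 3.00 | 1 | 91 |
| west | 6.00 | 2 | 90 |
| west | 15.0 | 0 | 87 |
| west | 40.0 | 1 | 86 |

(standard deviation of a reading: 1.5 percentage points)

- "hardly changes" means that all values lie within two and a half points (for a concentration: within two and a half percent of the largest)

- [complex with two exchanged] at the end for zeta, theta, eta, epsilon, in this order
- the course of these numbers from the first flask to the last (falls, then rises / falls all the way / hardly changes / rises all the way / rises, then falls)

The west loss of 0.118 M lies near c(incoming ligand), 0.132 M, and below c(scavenger), 0.165 M. We therefore take incoming ligand as the limiting reagent, and b = c(incoming ligand)/c(starting complex) as the exchanges its charge pays for per complex.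

Now follow one molecule. Each ligand comes to a fork: starting complex or complex with one exchanged, with odds s per molecule in favour of the latter. If a fraction x of the charge has been touched, a touched molecule takes a second ligand with chance about s·x/2. So the product fraction is y = s·x·x/2. A product molecule costs two ligands, and counting them gives x = b − y.

Which numbers matter? The charge of ligand enters squared and s to the first power. The scavenger doesn't enter this reckoning. Time hardly enters in epsilon: north-west gives a first-order constant of 0.0402 /h, so the ligand's life there, its charge over its first rate of use, is 3.28 h, shorter than 50 h. In zeta that life is 82.0 h, longer than 50 h, so the row should first rise with the charge.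

That leaves s. The north-west reading at 15.0 h, 17% of product with 44.0% touched, gives s = 1.76, the selectivity factor, those odds per molecule, with the scatter of 1.5 percentage points on it. For epsilon, b = 0.132, and we reckon 0.0125 M.

The forecast, on the ground that “The reaction stops when the ligand is spent”, gives 0.024 M, 0.045 M, 0.023 M, 0.008 M: rises, then falls.

The flask gives 0.0207 M, 0.0353 M, 0.0274 M, 0.0110 M: rises, then falls.

    starting complex + incoming ligand → leaving ligand + complex with one exchanged (k = 0.00514 /M/min)
    complex with one exchanged + incoming ligand → leaving ligand + complex with two exchanged (k = 0.00760 /M/min)
    complex with two exchanged + incoming ligand → leaving ligand + complex with three exchanged (k = 4.39 × 10⁻⁴ /M/min)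
    complex with three exchanged + incoming ligand → leaving ligand + complex with four exchanged (k = 0.0175 /M/min)
    leaving ligand + incoming ligand ⇌ idle adduct, settled at all times (K = 2.51 /M)
    scavenger + leaving ligand → scavenged by-product (k = 0.323 /M/min)

Epsilon's 0.0110 M stands against our 0.0125 M from s = 1.76. In eta, with incoming ligand at 0.819% of its charge, the same s gives 0.0303 M, and the flask holds 0.0274 M. The largest single effect in epsilon is the consumption of incoming ligand: with that consumption taken away, c(complex with two exchanged) at the end in epsilon goes from 0.0110 M to 0.643 M.

The data come from a simulation from invented constants, noise included.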